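**Plan**
- Retrosynthesis: the 8-OH is traced back to an 8-OMe and the saturated C1'–C2' bond of the side chain to an E alkene. Ring B (the lactone) is then cut at C4–C4a and at O2–C3 in one stroke, giving 2-bromo-4,6-dimethoxybenzoic acid and (E)-trideca-1,3-dien-8-one.
- The diene is cut at its C2–C3 bond (Suzuki coupling), at its C3=C4 alkene (cross-metathesis) and at the ketone (Grignard addition to a nitrile).
- Enabling feature: C3 is a carbinol carbon whose neighbour C1' can be made sp2, so C3–C1'–C2' can act as an allyl unit. The carboxyl carbon C1 on C8a of ring A stands ortho to C4a, so an aryl–palladium at C4a and the carboxylate oxygen O2 can span C4 and C3 of a diene terminus.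
- Forward: ring A is bought; the diene chain is built linearly; ring B closes in a palladium-catalysed [4+2] heteroannulation; alkene hydrogenation and selective 8-O-demethylation finish.
- Stereochemistry: the only stereocentre, C3, is set in the annulation by the chiral phosphine on palladium and is not touched afterwards.

Key step: step 6

Assumption: the sense of induction of the chiral ligand in step 6 cannot be predicted with certainty, so the ligand antipode that leads to (S)-13 is identified in a small trial run and then used; both antipodes are accessible.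

**Step 1**
Reactants: 1 1-bromo-3,5-dimethoxybenzene
Product: 3 2-bromo-4,6-dimethoxybenzaldehyde, via iminium chloride 2 (not isolated)
Conditions: POCl3, DMF, 0 → 95 °C; then ice/H2O
Reagents that add atoms: DMF, CN(C)C=O (formyl carbon); water, O (carbonyl oxygen); POCl3, O=P(Cl)(Cl)Cl (supplies only the chloride counter-ion of 2)
Why: Vilsmeier–Haack formylation should take place at the ring carbon para to one methoxy and ortho to the other (next to bromine) in preference to the carbon flanked by both methoxy groups, and the aryl iminium salt is hydrolysed on work-up.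

**Step 2**
Reactants: 3 2-bromo-4,6-dimethoxybenzaldehyde
Product: 4 2-bromo-4,6-dimethoxybenzoic acid
Conditions: NaClO2, NaH2PO4, 2-methyl-2-butene, t-BuOH/H2O, rt
Reagents that add atoms: sodium chlorite, [Na+].[O-]Cl=O
Why: Pinnick oxidation converts the aldehyde into the acid through chlorous acid, while 2-methyl-2-butene traps HOCl so that the electron-rich ring is not chlorinated; the aryl bromide and ethers are inert.

**Step 3**
Reactants: 5 pentylmagnesium bromide; 6 hex-5-enenitrile
Product: 8 undec-10-en-6-one, via N-magnesio ketimine 7 (not isolated)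
Conditions: 5 (1.2 equiv), CuBr (2 mol %), THF, reflux; then 1 M HCl, 0 °C → rt
Reagents that add atoms: water, O
Why: Grignard addition to a nitrile stops at the N-magnesio ketimine, so no tertiary alcohol can form, and acidic hydrolysis gives the ketone; CuBr catalysis favours addition over α-deprotonation and the terminal alkene is inert.

**Step 4**
Reactants: 8 undec-10-en-6-one; 9 4,4,5,5-tetramethyl-2-vinyl-1,3,2-dioxaborolane
Product: 10 (E)-11-(4,4,5,5-tetramethyl-1,3,2-dioxaborolan-2-yl)undec-10-en-6-one
Conditions: second-generation Grubbs catalyst RuCl2(=CHPh)(PCy3)(H2IMes) (3 mol %), 9 (2 equiv), CH2Cl2, 40 °C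
Reagents that add atoms: none
Why: Olefin cross-metathesis of a terminal alkene with the vinyl boronate should give the E alkenyl boronate, the bulky boronate ester favouring the E geometry and loss of ethene driving the reaction; the ketone is inert to the ruthenium carbene.

**Step 5**
Reactants: 10 (E)-alkenyl boronate; 11 vinyl bromide
Product: 12 (E)-trideca-1,3-dien-8-one
Conditions: Pd(PPh3)4 (5 mol %), 11 (1 M in THF, 3 equiv), 2 M aq. K2CO3, THF, 60 °C, sealed vessel; product stored cold with BHT
Reagents that add atoms: none
Why: Suzuki–Miyaura alkenyl–alkenyl coupling proceeds with retention of the boronate geometry and should give the (E)-1-substituted 1,3-diene; the carbonate base leaves the ketone untouched.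

**Step 6**
Reactants: 4 2-bromo-4,6-dimethoxybenzoic acid; 12 (E)-trideca-1,3-dien-8-one
Product: 13 (S)-6,8-dimethoxy-3-[(E)-6-oxoundec-1-en-1-yl]-3,4-dihydro-1H-isochromen-1-one
Conditions: Pd2(dba)3·CHCl3 (2.5 mol %), chiral sulfinamide monophosphine TY-Phos (6 mol %, antipode giving (S)-13), K2CO3 (2 equiv), 12 (1.5 equiv), 1,4-dioxane, 70 °C
Reagents that add atoms: none
Why: Proposed new method: oxidative addition of the C–Br bond of 4 to zerovalent palladium gives an arylpalladium species with the ortho carboxylate as internal ligand; the unsubstituted terminal C=C of diene 12 inserts with aryl transfer to its CH2 carbon (C4–C4a bond) and the resulting η3-allylpalladium is captured at its proximal terminus by the carboxylate oxygen (O2–C3 bond), returning zerovalent palladium. The closest known reaction types are the palladium-catalysed heteroannulation of 1,3-dienes by ortho-functionalised aryl halides and its enantioselective Heck/Tsuji–Trost variant with 2-halophenols and 2-haloanilines; the step goes beyond them in using a carboxylate as the internal nucleophile under asymmetric control on a 1-alkyl diene. Ring B closes in a 6-exo mode on the allyl unit, the C1'=C2' alkene staying outside the ring, whereas attack at the distal allyl terminus would require an eight-membered ring. The C3 stereocentre is under catalyst control: the chiral monophosphine differentiates the diene faces in the insertion, and C–O bond formation on the configurationally defined allyl is then stereospecific. The step needs insertion at the terminal and not the internal alkene (sterics plus formation of the stabilised allyl), C–O closure faster than β-hydride elimination (the carboxylate is held next to C3 of the η3-allyl) and no ketone α-arylation (the carbonate base does not enolise the remote ketone). The E alkene that remains is a helper that is removed in step 7.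

**Step 7**
Reactants: 13 (S)-alkenyl lactone
Product: 14 (R)-6,8-dimethoxy-3-(6-oxoundecyl)-3,4-dihydro-1H-isochromen-1-one
Conditions: H2 (3 bar), RhCl(PPh3)3 (5 mol %), toluene/EtOH 1:1, rt
Reagents that add atoms: none
Why: Homogeneous hydrogenation with Wilkinson's catalyst should reduce the disubstituted C=C without touching the ketone, lactone or arene and without hydrogenolysis of the allylic C3–O bond; C3 is not involved, and its descriptor changes from S to R only because the saturated chain now ranks below C4.

**Step 8**
Reactants: 14 (R)-6,8-dimethoxy lactone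
Product: 16 (R)-8-hydroxy-6-methoxy-3-(6-oxoundecyl)-3,4-dihydro-1H-isochromen-1-one, via aryl dichloroborinate 15 (not isolated)
Conditions: BCl3 (1 M in CH2Cl2, 2.5 equiv), CH2Cl2, −78 → 0 °C; then H2O
Reagents that add atoms: BCl3, ClB(Cl)Cl (its BCl2 group is carried only in 15 and is lost on work-up; 16 gains hydrogen only)
Why: Chelation-controlled aryl methyl ether cleavage: BCl3 binds between the lactone carbonyl and the peri methoxy on C8 and chloride removes that methyl only, the 6-methoxy having no neighbouring carbonyl; the ketone, lactone and C3 should survive at low temperature.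

**Compound list**
1 | 1-bromo-3,5-dimethoxybenzene | COc1cc(Br)cc(OC)c1 | starting material
2 | N-[(2-bromo-4,6-dimethoxyphenyl)methylidene]-N-methylmethanaminium chloride | COc1cc(OC)c(C=[N+](C)C)c(Br)c1.[Cl-] | intermediate (not isolated)
3 | 2-bromo-4,6-dimethoxybenzaldehyde | COc1cc(OC)c(C=O)c(Br)c1 | intermediate
4 | 2-bromo-4,6-dimethoxybenzoic acid | COc1cc(OC)c(C(=O)O)c(Br)c1 | intermediate
5 | pentylmagnesium bromide | CCCCC[Mg]Br | starting material
6 | hex-5-enenitrile | C=CCCCC#N | starting material
7 | N-(bromomagnesio) ketimine of undec-10-en-6-one | CCCCCC(=N[Mg]Br)CCCC=C | intermediate (not isolated)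
8 | undec-10-en-6-one | CCCCCC(=O)CCCC=C | intermediate
9 | 4,4,5,5-tetramethyl-2-vinyl-1,3,2-dioxaborolane | C=CB1OC(C)(C)C(C)(C)O1 | starting material
10 | (E)-11-(4,4,5,5-tetramethyl-1,3,2-dioxaborolan-2-yl)undec-10-en-6-one | CCCCCC(=O)CCC/C=C/B1OC(C)(C)C(C)(C)O1 | intermediate
11 | vinyl bromide (bromoethene) | C=CBr | starting material
12 | (E)-trideca-1,3-dien-8-one | CCCCCC(=O)CCC/C=C/C=C | intermediate
13 | (S)-6,8-dimethoxy-3-[(E)-6-oxoundec-1-en-1-yl]-3,4-dihydro-1H-isochromen-1-one | CCCCCC(=O)CCC/C=C/[C@@H]1Cc2cc(OC)cc(OC)c2C(=O)O1 | intermediate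
14 | (R)-6,8-dimethoxy-3-(6-oxoundecyl)-3,4-dihydro-1H-isochromen-1-one | CCCCCC(=O)CCCCC[C@@H]1Cc2cc(OC)cc(OC)c2C(=O)O1 | intermediate
15 | (R)-8-(dichloroboryloxy)-6-methoxy-3-(6-oxoundecyl)-3,4-dihydro-1H-isochromen-1-one | CCCCCC(=O)CCCCC[C@@H]1Cc2cc(OC)cc(OB(Cl)Cl)c2C(=O)O1 | intermediate (not isolated)
16 | (R)-8-hydroxy-6-methoxy-3-(6-oxoundecyl)-3,4-dihydro-1H-isochromen-1-one | CCCCCC(=O)CCCCC[C@@H]1Cc2cc(OC)cc(O)c2C(=O)O1 | target

**Step count**
Total steps: 8. Longest linear sequence: 6 steps (steps 3 to 8, from 5 and 6); the aryl branch (steps 1 and 2) joins at step 6.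

**Steps most likely to fail**

1. Step 6 (proposed new method). The diene insertion may show poor enantiofacial discrimination. The enantiomeric purity may also erode through reversible ionisation of the allylic lactone C–O bond by zerovalent palladium, and β-hydride elimination from the allyl intermediate may outrun C–O closure. The fallback uses only known chemistry and takes the C3 configuration from a resolved epoxide; it sets out from 4 and comes back at 14.
   - Epoxide: 7-bromohept-1-ene F1 is converted (Mg, THF) into hept-6-en-1-ylmagnesium bromide F2, which is acylated with hexanoyl chloride (Fe(acac)3 3 mol %, THF, −78 °C) to tridec-12-en-6-one F3. Ketalisation (ethylene glycol, TsOH, benzene, Dean–Stark) gives 2-(hept-6-en-1-yl)-2-pentyl-1,3-dioxolane F4. Epoxidation (mCPBA, NaHCO3, CH2Cl2) gives racemic 2-[5-(oxiran-2-yl)pentyl]-2-pentyl-1,3-dioxolane F5. Jacobsen hydrolytic kinetic resolution ((salen)Co(OAc), the antipode that hydrolyses the (S)-epoxide, 0.55 equiv H2O) leaves (R)-2-[5-(oxiran-2-yl)pentyl]-2-pentyl-1,3-dioxolane F6.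
   - Arene: acid 4 is turned with (COCl)2 and catalytic DMF into 2-bromo-4,6-dimethoxybenzoyl chloride F7 and then with Et2NH/Et3N into 2-bromo-N,N-diethyl-4,6-dimethoxybenzamide F8. Bromine–lithium exchange (n-BuLi, THF, −78 °C) gives N,N-diethyl-2-lithio-4,6-dimethoxybenzamide F9.
   - Union: after transmetallation (MgBr2·OEt2, then CuI 10 mol %), F9 opens F6 at its CH2 terminus without touching the stereocentre, giving (R)-N,N-diethyl-2-[2-hydroxy-7-(2-pentyl-1,3-dioxolan-2-yl)heptyl]-4,6-dimethoxybenzamide F10. Heating in 2 M HCl/1,4-dioxane (90 °C) closes the lactone and removes the dioxolane, which gives 14; the route continues with step 8.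

2. Step 7. On the rhodium catalyst the C=C may migrate toward C3 to an enol lactone, which would scramble C3, or the allylic C3–O bond may be ionised and hydrogenolysed. The fallback sets out from 13 and comes back at 14. It replaces metal-catalysed hydrogenation by metal-free diimide reduction (KO2CN=NCO2K, AcOH, MeOH, 0 °C → rt, in portions). This is a concerted syn transfer of H2 with no metal hydride or allyl-metal pathway, and it leaves the ketone and lactone alone. It makes no new compound (F0).

3. Step 4. The cross-metathesis may give incomplete E selectivity or homodimerise 8, and a Z boronate would be carried on as a Z diene into the key step. The fallback sets out from 8 and comes back at 12, bypassing steps 4 and 5 and building the diene by carbonyl olefination. Cross-metathesis of 8 with acrolein (3 equiv, second-generation Hoveyda–Grubbs catalyst RuCl2(=CH-C6H4-2-O-i-Pr)(H2IMes), CH2Cl2, 40 °C) gives (E)-7-oxododec-2-enal F11. Aldehyde-selective Wittig methylenation (Ph3P=CH2 from Ph3PCH3Br and KN(SiMe3)2, 1.05 equiv, THF, −78 °C) then gives 12.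

**Further compounds**
F1 | step 6 | 7-bromohept-1-ene | C=CCCCCCBr
F2 | step 6 | hept-6-en-1-ylmagnesium bromide | C=CCCCCC[Mg]Br
F3 | step 6 | tridec-12-en-6-one | CCCCCC(=O)CCCCCC=C
F4 | step 6 | 2-(hept-6-en-1-yl)-2-pentyl-1,3-dioxolane | CCCCCC1(OCCO1)CCCCCC=C
F5 | step 6 | racemic 2-[5-(oxiran-2-yl)pentyl]-2-pentyl-1,3-dioxolane | CCCCCC1(OCCO1)CCCCCC1CO1
F6 | step 6 | (R)-2-[5-(oxiran-2-yl)pentyl]-2-pentyl-1,3-dioxolane | CCCCCC1(OCCO1)CCCCC[C@@H]1CO1
F7 | step 6 | 2-bromo-4,6-dimethoxybenzoyl chloride | COc1cc(OC)c(C(=O)Cl)c(Br)c1
F8 | step 6 | 2-bromo-N,N-diethyl-4,6-dimethoxybenzamide | CCN(CC)C(=O)c1c(Br)cc(OC)cc1OC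
F9 | step 6 | N,N-diethyl-2-lithio-4,6-dimethoxybenzamide | CCN(CC)C(=O)c1c([Li])cc(OC)cc1OC
F10 | step 6 | (R)-N,N-diethyl-2-[2-hydroxy-7-(2-pentyl-1,3-dioxolan-2-yl)heptyl]-4,6-dimethoxybenzamide | CCCCCC1(OCCO1)CCCCC[C@@H](O)Cc1cc(OC)cc(OC)c1C(=O)N(CC)CC
F0 | step 7 | none | none
F11 | step 4 | (E)-7-oxododec-2-enal | CCCCCC(=O)CCC/C=C/C=O
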